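**Retrosynthetic overview**
1. Target ⇐ acetylation and Morita–Baylis–Hillman hydroxymethylation (CH2O) of epoxy-hydroxy-enone 18 ⇐ ketal hydrolysis and Luche reduction of epoxy ketone 16.
2. 16 ⇐ hydroxyl-directed nucleophilic epoxidation of carbinol 15 ⇐ C5–C1′ bond by Cr/Ni coupling of iodo quinone monoketal 13 (from 2-iodophenol) with trienal 10.
3. Key disconnection: C7′–C8′ (sp2–sp3) by nickel-catalysed reductive cross-electrophile coupling of the primary alkyl radical from epoxy bromide 2 with trienyl bromide 8.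
4. 8 ⇐ (E)-3-methylpent-2-en-4-yn-1-ol + (E)-2-bromo-1-iodopropene (propyne + IBr); 2 ⇐ Shi epoxidation of 5-bromo-2-methylpent-2-ene.
5. Ring order: side-chain oxirane (step 1), then the carbocycle carried over from the arene by dearomatisation (step 6), then the ring oxirane (step 8).

Numbering used: ring C1 (C=O), C2 (bears CH2OAc), C3, C4 (CHOH), C5 (quaternary oxirane carbon), C6 (oxirane CH); side chain C1′ (carbinol) to C12′, oxirane at C10′–C11′. The target is 4S,5R,6R,1′S,10′R.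

Assumption: compounds 1, 3, 5, 11 and 19 are bought (propyne as cylinder gas, formaldehyde as formalin).

**Step 1**
Reactants: 1 5-bromo-2-methylpent-2-ene
Product: 2 (3R)-3-(2-bromoethyl)-2,2-dimethyloxirane
Conditions: 1,2:4,5-di-O-isopropylidene-β-D-erythro-2,3-hexodiulo-2,6-pyranose (Shi ketone from D-fructose, 0.3 equiv), Oxone (KHSO5), K2CO3, n-Bu4NHSO4 (cat.), MeCN–dimethoxymethane / aq. Na2B4O7 buffer, pH 10.5, 0 °C
Reagents that add atoms: potassium peroxymonosulfate (Oxone), [K+].[O-]S(=O)(=O)OO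
Why: Shi asymmetric epoxidation, in which the dioxirane of the D-fructose-derived ketone reacts through the spiro transition state that gives the R oxirane (C10′) from R–CH=CMe2 olefins, while the primary bromide is inert to the dioxirane.

**Step 2**
Reactants: 3 propyne
Product: 4 (E)-2-bromo-1-iodoprop-1-ene
Conditions: IBr, CH2Cl2, −78 °C
Reagents that add atoms: iodine monobromide, BrI
Why: Electrophilic anti iodobromination of the alkyne, the iodonium ion being opened by bromide at the methyl-bearing carbon from the opposite face, which gives the E isomer with the more reactive C–I bond at the terminus.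

**Step 3**
Reactants: 5 (E)-3-methylpent-2-en-4-yn-1-ol; 4 (E)-2-bromo-1-iodoprop-1-ene
Product: 8 (2E,4E,6E)-7-bromo-3-methylocta-2,4,6-trien-1-ol, via O-zirconated dienylzirconocene chloride 6 (not isolated), via dienylzinc chloride 7 (not isolated)
Conditions: Cp2Zr(H)Cl (2.1 equiv), THF, 0 °C → rt; ZnCl2 (1.1 equiv); then 4 (1.1 equiv), Pd(PPh3)4 (5 mol %), rt; aq. NH4Cl
Reagents that add atoms: none
Why: Syn hydrozirconation of the terminal alkyne, Zr→Zn transmetalation and Negishi coupling, in which zerovalent palladium inserts only into the C–I bond of 4 with retention, so the 4E and 6E geometries are fixed and the vinyl bromide is kept for step 4.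

**Step 4 (key step)**
Reactants: 8 (2E,4E,6E)-7-bromo-3-methylocta-2,4,6-trien-1-ol; 2 (3R)-3-(2-bromoethyl)-2,2-dimethyloxirane
Product: 9 (2E,4E,6E)-9-[(2R)-3,3-dimethyloxiran-2-yl]-3,7-dimethylnona-2,4,6-trien-1-ol
Conditions: NiBr2(dme) (10 mol %), 4,4′-di-tert-butyl-2,2′-bipyridine (10 mol %), NaI (0.25 equiv), Mn powder (2 equiv), 2 (1.5 equiv), DMPU, 25–40 °C
Reagents that add atoms: none
Why: Nickel-catalysed reductive cross-electrophile coupling (radical sp2–sp3 coupling), in which low-valent nickel abstracts the halogen of 2 to give the primary 2-(oxiranyl)ethyl radical, this radical is captured by the dienylnickel bromide formed from 8, and reductive elimination makes the C7′–C8′ bond with retention of the 6E geometry; the radical centre is two carbons away from the oxirane, so the ring does not open and C10′ is untouched.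

**Step 5**
Reactants: 9 (2E,4E,6E)-9-[(2R)-3,3-dimethyloxiran-2-yl]-3,7-dimethylnona-2,4,6-trien-1-ol
Product: 10 (2E,4E,6E)-9-[(2R)-3,3-dimethyloxiran-2-yl]-3,7-dimethylnona-2,4,6-trienal
Conditions: MnO2 (15 equiv), CH2Cl2, rt
Reagents that add atoms: none
Why: Chemoselective allylic oxidation with activated MnO2 under neutral conditions, which leaves the oxirane and the all-E triene unchanged.

**Step 6**
Reactants: 11 2-iodophenol
Product: 13 2-iodo-4,4-dimethoxycyclohexa-2,5-dien-1-one, via 2-iodo-4-methoxyphenol 12 (not isolated)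
Conditions: PhI(OAc)2 (2.2 equiv), MeOH, 0 °C → rt
Reagents that add atoms: methanol, CO
Why: Oxidative dearomatisation with a hypervalent iodine reagent, the phenoxenium ion being trapped by methanol at the free para position and the resulting 4-methoxyphenol oxidised again to the p-quinone monoketal, which masks the future C1 ketone and leaves iodine alpha to the free carbonyl.

**Step 7**
Reactants: 13 2-iodo-4,4-dimethoxycyclohexa-2,5-dien-1-one; 10 (2E,4E,6E)-9-[(2R)-3,3-dimethyloxiran-2-yl]-3,7-dimethylnona-2,4,6-trienal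
Product: 15 2-[(1S,2E,4E,6E)-9-[(2R)-3,3-dimethyloxiran-2-yl]-1-hydroxy-3,7-dimethylnona-2,4,6-trien-1-yl]-4,4-dimethoxycyclohexa-2,5-dien-1-one, via alkenylchromium dichloride 14 (not isolated)
Conditions: CrCl2 (4 equiv), N-[2-(4-isopropyl-4,5-dihydro-1,3-oxazol-2-yl)-6-methylphenyl]methanesulfonamide (valinol-derived; the enantiomer that gives the 1′S carbinol, 4.4 equiv), Et3N (4.4 equiv), THF, rt; then NiCl2 (0.2 equiv), 13 (2 equiv), 10, rt; aqueous sodium serinate work-up
Reagents that add atoms: none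
Why: Asymmetric Nozaki–Hiyama–Kishi coupling, in which nickel activates the C–I bond, transmetalation gives alkenylchromium 14, this adds 1,2 to the aldehyde of 10 only (ketone, ketal and oxirane are tolerated), and the chromium-bound chiral sulfonamide ligand selects the aldehyde face to set C1′ as S.

**Step 8**
Reactants: 15 2-[(1S,2E,4E,6E)-9-[(2R)-3,3-dimethyloxiran-2-yl]-1-hydroxy-3,7-dimethylnona-2,4,6-trien-1-yl]-4,4-dimethoxycyclohexa-2,5-dien-1-one
Product: 16 (1S,6R)-1-[(1S,2E,4E,6E)-9-[(2R)-3,3-dimethyloxiran-2-yl]-1-hydroxy-3,7-dimethylnona-2,4,6-trien-1-yl]-5,5-dimethoxy-7-oxabicyclo[4.1.0]hept-3-en-2-one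
Conditions: t-BuOOH (2.0 equiv), n-BuLi (1.5 equiv), THF, −78 → −20 °C
Reagents that add atoms: tert-butyl hydroperoxide, CC(C)(C)OO
Why: Proposed new method: hydroxyl-directed Weitz–Scheffer epoxidation of an α-(1-hydroxyalkyl) dienone, the closest known type being the syn-selective lithium tert-butylperoxide epoxidation of hydroxy-substituted electron-poor alkenes; the C1′ hydroxyl binds the peroxide (OH···O or O–Li–O bridge) and delivers it to C6 of the carbinol-bearing alkene only, from the face on which the carbinol oxygen sits in the rotamer that puts C1′–H next to the ring carbonyl (allylic 1,2-strain) and the trienyl group on the far face, so ring closure gives the 5S,6R oxirane (numbering above) from the 1′S carbinol, while the other enone alkene has no anchor and the electron-rich triene is inert to the peroxide anion.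

**Step 9**
Reactants: 16 (1S,6R)-1-[(1S,2E,4E,6E)-9-[(2R)-3,3-dimethyloxiran-2-yl]-1-hydroxy-3,7-dimethylnona-2,4,6-trien-1-yl]-5,5-dimethoxy-7-oxabicyclo[4.1.0]hept-3-en-2-one
Product: 17 (1S,2S,6R)-1-[(1S,2E,4E,6E)-9-[(2R)-3,3-dimethyloxiran-2-yl]-1-hydroxy-3,7-dimethylnona-2,4,6-trien-1-yl]-5,5-dimethoxy-7-oxabicyclo[4.1.0]hept-3-en-2-ol
Conditions: NaBH4, CeCl3·7H2O, MeOH, −78 °C
Reagents that add atoms: none
Why: Luche 1,2-reduction, in which external methoxyborohydride attacks the C4 carbonyl from the face of the oxirane oxygen, anti to the bulky side chain on the adjacent quaternary C5, giving the 4S alcohol trans to the epoxide.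

**Step 10**
Reactants: 17 (1S,2S,6R)-1-[(1S,2E,4E,6E)-9-[(2R)-3,3-dimethyloxiran-2-yl]-1-hydroxy-3,7-dimethylnona-2,4,6-trien-1-yl]-5,5-dimethoxy-7-oxabicyclo[4.1.0]hept-3-en-2-ol
Product: 18 (1R,5S,6S)-6-[(1S,2E,4E,6E)-9-[(2R)-3,3-dimethyloxiran-2-yl]-1-hydroxy-3,7-dimethylnona-2,4,6-trien-1-yl]-5-hydroxy-7-oxabicyclo[4.1.0]hept-3-en-2-one
Conditions: pyridinium p-toluenesulfonate (0.2 equiv), acetone–H2O (10:1), 0 °C → rt
Reagents that add atoms: water, O
Why: Acid-catalysed hydrolysis of the allylic dimethyl ketal through a vinyl-stabilised oxocarbenium ion, the weak buffered acid being chosen to spare both oxiranes and the trienyl carbinol, with no stereocentre touched.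

**Step 11**
Reactants: 18 (1R,5S,6S)-6-[(1S,2E,4E,6E)-9-[(2R)-3,3-dimethyloxiran-2-yl]-1-hydroxy-3,7-dimethylnona-2,4,6-trien-1-yl]-5-hydroxy-7-oxabicyclo[4.1.0]hept-3-en-2-one; 19 formaldehyde
Product: 20 (1R,5S,6R)-6-[(1S,2E,4E,6E)-9-[(2R)-3,3-dimethyloxiran-2-yl]-1-hydroxy-3,7-dimethylnona-2,4,6-trien-1-yl]-5-hydroxy-3-(hydroxymethyl)-7-oxabicyclo[4.1.0]hept-3-en-2-one
Conditions: 37% aq. CH2O, 4-(dimethylamino)pyridine (0.3 equiv), THF–H2O, rt
Reagents that add atoms: none
Why: Morita–Baylis–Hillman hydroxymethylation, in which the amine adds to C3 of the enone, the enolate is trapped at C2 by formaldehyde and elimination restores the enone, a reaction established on 4-oxygenated 5,6-epoxycyclohex-2-enones; no stereocentre is formed.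

**Step 12**
Reactants: 20 (1R,5S,6R)-6-[(1S,2E,4E,6E)-9-[(2R)-3,3-dimethyloxiran-2-yl]-1-hydroxy-3,7-dimethylnona-2,4,6-trien-1-yl]-5-hydroxy-3-(hydroxymethyl)-7-oxabicyclo[4.1.0]hept-3-en-2-one
Product: 21 [(1R,5S,6R)-6-[(1S,2E,4E,6E)-9-[(2R)-3,3-dimethyloxiran-2-yl]-1-hydroxy-3,7-dimethylnona-2,4,6-trien-1-yl]-5-hydroxy-2-oxo-7-oxabicyclo[4.1.0]hept-3-en-3-yl]methyl acetate (CNP0321992.1)
Conditions: AcCl (1.05 equiv), 2,4,6-collidine, CH2Cl2, −78 °C
Reagents that add atoms: acetyl chloride, CC(Cl)=O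
Why: Selective O-acetylation of the primary allylic alcohol, the two secondary hydroxyls flanking the quaternary C5 being far slower at −78 °C.

**Compound list**
1 | 5-bromo-2-methylpent-2-ene | CC(C)=CCCBr | starting material
2 | (3R)-3-(2-bromoethyl)-2,2-dimethyloxirane | BrCC[C@H]1OC1(C)C | intermediate
3 | propyne | CC#C | starting material
4 | (E)-2-bromo-1-iodoprop-1-ene | C/C(Br)=C\I | intermediate
5 | (E)-3-methylpent-2-en-4-yn-1-ol | C#C/C(C)=C/CO | starting material
6 | chloro[(1E,3E)-5-(chlorozirconocenyloxy)-3-methylpenta-1,3-dien-1-yl]zirconocene (O-zirconated dienylzirconocene chloride) | Cl[Zr](C1C=CC=C1)(C1C=CC=C1)/C=C/C(C)=C/CO[Zr](Cl)(C1C=CC=C1)C1C=CC=C1 | intermediate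
7 | [(1E,3E)-5-(chlorozirconocenyloxy)-3-methylpenta-1,3-dien-1-yl]zinc chloride (dienylzinc chloride) | Cl[Zn]/C=C/C(C)=C/CO[Zr](Cl)(C1C=CC=C1)C1C=CC=C1 | intermediate
8 | (2E,4E,6E)-7-bromo-3-methylocta-2,4,6-trien-1-ol | OC/C=C(C)/C=C/C=C(\C)Br | intermediate
9 | (2E,4E,6E)-9-[(2R)-3,3-dimethyloxiran-2-yl]-3,7-dimethylnona-2,4,6-trien-1-ol | OC/C=C(C)/C=C/C=C(\C)CC[C@H]1OC1(C)C | intermediate
10 | (2E,4E,6E)-9-[(2R)-3,3-dimethyloxiran-2-yl]-3,7-dimethylnona-2,4,6-trienal | O=C/C=C(C)/C=C/C=C(\C)CC[C@H]1OC1(C)C | intermediate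
11 | 2-iodophenol | Oc1ccccc1I | starting material
12 | 2-iodo-4-methoxyphenol | COc1ccc(O)c(I)c1 | intermediate
13 | 2-iodo-4,4-dimethoxycyclohexa-2,5-dien-1-one | COC1(OC)C=CC(=O)C(I)=C1 | intermediate
14 | (3,3-dimethoxy-6-oxocyclohexa-1,4-dien-1-yl)chromium dichloride (alkenylchromium dichloride; chiral sulfonamide ligand not drawn) | COC1(OC)C=CC(=O)C([Cr](Cl)Cl)=C1 | intermediate
15 | 2-[(1S,2E,4E,6E)-9-[(2R)-3,3-dimethyloxiran-2-yl]-1-hydroxy-3,7-dimethylnona-2,4,6-trien-1-yl]-4,4-dimethoxycyclohexa-2,5-dien-1-one | COC1(OC)C=CC(=O)C(=C1)[C@@H](O)/C=C(C)/C=C/C=C(\C)CC[C@H]2OC2(C)C | intermediate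
16 | (1S,6R)-1-[(1S,2E,4E,6E)-9-[(2R)-3,3-dimethyloxiran-2-yl]-1-hydroxy-3,7-dimethylnona-2,4,6-trien-1-yl]-5,5-dimethoxy-7-oxabicyclo[4.1.0]hept-3-en-2-one | C1=CC(=O)[C@@]2([C@@H](O)/C=C(C)/C=C/C=C(\C)CC[C@H]3OC3(C)C)O[C@H]2C1(OC)OC | intermediate
17 | (1S,2S,6R)-1-[(1S,2E,4E,6E)-9-[(2R)-3,3-dimethyloxiran-2-yl]-1-hydroxy-3,7-dimethylnona-2,4,6-trien-1-yl]-5,5-dimethoxy-7-oxabicyclo[4.1.0]hept-3-en-2-ol | C1=C[C@H](O)[C@@]2([C@@H](O)/C=C(C)/C=C/C=C(\C)CC[C@H]3OC3(C)C)O[C@H]2C1(OC)OC | intermediate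
18 | (1R,5S,6S)-6-[(1S,2E,4E,6E)-9-[(2R)-3,3-dimethyloxiran-2-yl]-1-hydroxy-3,7-dimethylnona-2,4,6-trien-1-yl]-5-hydroxy-7-oxabicyclo[4.1.0]hept-3-en-2-one | C1=C[C@H](O)[C@@]2([C@@H](O)/C=C(C)/C=C/C=C(\C)CC[C@H]3OC3(C)C)O[C@H]2C1=O | intermediate
19 | formaldehyde | C=O | starting material
20 | (1R,5S,6R)-6-[(1S,2E,4E,6E)-9-[(2R)-3,3-dimethyloxiran-2-yl]-1-hydroxy-3,7-dimethylnona-2,4,6-trien-1-yl]-5-hydroxy-3-(hydroxymethyl)-7-oxabicyclo[4.1.0]hept-3-en-2-one | OCC1=C[C@H](O)[C@@]2([C@@H](O)/C=C(C)/C=C/C=C(\C)CC[C@H]3OC3(C)C)O[C@H]2C1=O | intermediate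
21 | [(1R,5S,6R)-6-[(1S,2E,4E,6E)-9-[(2R)-3,3-dimethyloxiran-2-yl]-1-hydroxy-3,7-dimethylnona-2,4,6-trien-1-yl]-5-hydroxy-2-oxo-7-oxabicyclo[4.1.0]hept-3-en-3-yl]methyl acetate | CC(=O)OCC1=C[C@H](O)[C@@]2([C@@H](O)/C=C(C)/C=C/C=C(\C)CC[C@H]3OC3(C)C)O[C@H]2C1=O | target

**Totals**
Total step count: 12. Longest linear sequence: 10 steps (steps 2, 3, 4, 5, 7, 8, 9, 10, 11, 12).

**Three steps most likely to fail**

Step 8 (directed epoxidation). The peroxide may attack the unsubstituted enone alkene, or oxygen may be delivered anti to the trienyl group in a carbinol–carbonyl chelate, which would give the wrong relative configuration. The fallback sets out from 13 and 10 and comes back at 17. It reaches the same ring configuration from the C1′ epimer and then resets C1′. Step 7 is run with the antipodal ligand to give the 1′R carbinol F4. Lithium tert-butylperoxide, now acting through the chelate sense, gives the (1′R)-epoxy ketone F5. MnO2 oxidises its only free hydroxyl to the diketone F6. Zn(BH4)2 (Et2O, −30 °C) then reduces both carbonyls to give 17: C4 is attacked from the oxirane face, and C1′ through the carbonyl–oxirane zinc chelate, the established erythro-selective reduction of α,β-epoxy ketones.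

Step 7 (asymmetric Cr/Ni coupling). Face selectivity with a conjugated trienal may be modest, and the quinone monoketal may suffer reductive aromatisation. The fallback sets out from 13 and 10 and comes back at 15. It moves the control of C1′ from the addition to a ketone reduction. The coupling is run without chiral ligand (CrCl2, cat. NiCl2, DMSO) to give the C1′-epimeric carbinols F2. MnO2 oxidises these to the trienoyl dienone F3. Reduction with (R)-1-methyl-3,3-diphenyltetrahydro-1H,3H-pyrrolo[1,2-c][1,3,2]oxazaborole and catecholborane at −78 °C, with the fully substituted ring carbon as the large group, gives the 1′S carbinol 15.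

Step 4 (radical cross-electrophile coupling). Risks are opening of the oxirane by halide and metal salts, homocoupling of 8, and partial loss of the 6E geometry. The fallback sets out from 2 and 8 and comes back at 9. It replaces the radical coupling by a polar two-electron one. Zinc insertion into 2 (Zn dust, LiCl, THF, 25 °C) gives {2-[(2R)-3,3-dimethyloxiran-2-yl]ethyl}zinc bromide F1. F1 (2.5 equiv, slow addition to allow for the free hydroxyl) is coupled with 8 using Pd(OAc)2 and 2-dicyclohexylphosphino-2′,6′-dimethoxybiphenyl (Negishi coupling) to give 9.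

**Further compounds**
F1 | step 4 | {2-[(2R)-3,3-dimethyloxiran-2-yl]ethyl}zinc bromide | Br[Zn]CC[C@H]1OC1(C)C
F2 | step 7 | 2-[(1RS,2E,4E,6E)-9-[(2R)-3,3-dimethyloxiran-2-yl]-1-hydroxy-3,7-dimethylnona-2,4,6-trien-1-yl]-4,4-dimethoxycyclohexa-2,5-dien-1-one | COC1(OC)C=CC(=O)C(=C1)C(O)/C=C(C)/C=C/C=C(\C)CC[C@H]2OC2(C)C
F3 | step 7 | 2-[(2E,4E,6E)-9-[(2R)-3,3-dimethyloxiran-2-yl]-3,7-dimethylnona-2,4,6-trienoyl]-4,4-dimethoxycyclohexa-2,5-dien-1-one | COC1(OC)C=CC(=O)C(=C1)C(=O)/C=C(C)/C=C/C=C(\C)CC[C@H]2OC2(C)C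
F4 | step 8 | 2-[(1R,2E,4E,6E)-9-[(2R)-3,3-dimethyloxiran-2-yl]-1-hydroxy-3,7-dimethylnona-2,4,6-trien-1-yl]-4,4-dimethoxycyclohexa-2,5-dien-1-one | COC1(OC)C=CC(=O)C(=C1)[C@H](O)/C=C(C)/C=C/C=C(\C)CC[C@H]2OC2(C)C
F5 | step 8 | (1S,6R)-1-[(1R,2E,4E,6E)-9-[(2R)-3,3-dimethyloxiran-2-yl]-1-hydroxy-3,7-dimethylnona-2,4,6-trien-1-yl]-5,5-dimethoxy-7-oxabicyclo[4.1.0]hept-3-en-2-one | C1=CC(=O)[C@@]2([C@H](O)/C=C(C)/C=C/C=C(\C)CC[C@H]3OC3(C)C)O[C@H]2C1(OC)OC
F6 | step 8 | (1S,6R)-1-[(2E,4E,6E)-9-[(2R)-3,3-dimethyloxiran-2-yl]-3,7-dimethylnona-2,4,6-trienoyl]-5,5-dimethoxy-7-oxabicyclo[4.1.0]hept-3-en-2-one | C1=CC(=O)[C@@]2(C(=O)/C=C(C)/C=C/C=C(\C)CC[C@H]3OC3(C)C)O[C@H]2C1(OC)OC
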